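Compound numbers refer to the list after the steps. Remark on locants: in the text, ring A is numbered C1 (ester carbon), C2 (hydroxyl), C3 (prenyl), C4 (pyran oxygen), C5 (pyran carbon) and C6 (arylethyl). Compound names use chromene numbering, in which these atoms are C6, C7, C8, C8a, C4a and C5. The target has no stereogenic centre.

## Analysis of the target

The target is a 2,2-dimethyl-2H-chromene whose benzene ring (ring A) is fully substituted with six different groups: methyl ester on C1, hydroxyl on C2, prenyl on C3, the pyran oxygen on C4, the pyran vinyl carbon on C5 and a 2-(4-hydroxyphenyl)ethyl chain on C6. There is no stereocentre, and the one ring alkene is cis by necessity, so the task is one of regiochemistry only. The sensitive groups are: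

- the prenyl group beside a phenol, which acid can close to a chroman and which oxidants and halogens attack;
- the styrene-like chromene alkene;
- the hydrogen-bonded methyl salicylate;
- the free phenol of the remote ring.

The difficulty is that no electrophilic substitution on a simple phenol can place six groups in this order, and a late chromene annulation on a resorcinol would have to choose between two oxygens.

The strategy rests on three features of ring A:

- The oxygen on C4 and the carbon on C5 are ortho neighbours, which is the pattern left when the two ends of an aryne triple bond are joined to the oxygen and carbon of a carbonyl group. Aldehyde 7 carries the oxygen and all five non-aromatic carbons of the pyran.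
- C6, the neighbour of C5, can be a bromine in that aryne. It steers the addition and later becomes the anchor for the arylethyl chain.
- The C2 oxygen lies between the two remaining CH positions and can direct a metalation to each in turn.

## Retrosynthetic reasoning

**Protecting groups (24 back to 22).** The two phenols are unmasked last. The remote phenol is carried as a triisopropylsilyl ether (23), because this group does not direct metalation and survives alkyllithiums. The C2 oxygen is carried as a methoxymethyl acetal (22), because it is the best available director for the two metalations and comes off easily once an ester is beside it.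

**C1 to ester carbon (22 back to 20).** The ester carbon is cut from C1. In 20, C1 is the only ring hydrogen left and is ortho to the acetal oxygen, so deprotonation there and trapping with a methoxycarbonyl electrophile gives the ester directly at the right oxidation level. Introducing the ester earlier is not possible, because the first metalation would go to the position between the two oxygens.

**C3 to prenyl (20 back to 16 and 17).** The prenyl group is cut from C3. In 16 this carbon lies between the acetal oxygen and the ring oxygen and is the most acidic ring position, so metalation and copper-mediated allylation with 17 places the prenyl group without ambiguity. Doing this before the ester is in place avoids an alkyllithium meeting an ester.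

**C6 to CH2 (16 back to 11 and 14).** The arylethyl chain is cut at the aryl to CH2 bond. This turns the chain into a styrene (14) and ring A into an aryl bromide (11), joined forward by hydroboration and sp2 to sp3 cross-coupling. The styrene 14 comes from 12 by ester cleavage to 13 and silylation. The coupling is placed before the metalations because a C–Br bond would not survive an alkyllithium.

**Pyran ring (11 back to 6 and 7).** Three bonds are cut at once: C4 to oxygen, C5 to carbon and oxygen to CMe2. Ring A becomes the aryne released from 6 and the pyran becomes enal 7. This is the disconnection that carries the strategy. A classical condensation of a phenol with 7 would need a free ortho position chosen among several. The aryne route instead has both new ring bonds placed by the bromine substituent, and that same bromine is needed in the next step.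

**Aryne precursor (6 back to 1).** The ortho-silyl triflate 6 comes from silyl ether 4 by bromine-lithium exchange, O-to-C silyl shift and triflation of phenolate 5. Silyl ether 4 comes from dibromophenol 3, which comes from the mono-acetal 2 of hydroquinone 1. The symmetry of 3 means either bromine can be exchanged with the same result, and the bromine that stays is the one the aryne step needs.

## Alternatives that were turned down

**Alternative 1:** Ring A is cut at C3–C4 and C5–C6. Forward, the fully substituted pyrone A2 adds the silyloxyacetylene A3 across its C3 and C6 in a Diels-Alder reaction, and a decarboxylative cycloreversion gives arene A1.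
- For: A1 carries ester, protected hydroxyl, prenyl and arylethyl in the right order with no aromatic substitution at all. Its C4 oxygen and free C5 are the only place where a later condensation with aldehyde 7 could close the pyran. On this point the alternative is stronger than the chosen route, which must metalate a crowded arene twice.
- Against: A2 is a pyrone with four different substituents whose own assembly would take about as many steps as the whole path to 11. Its 4-alkoxy group and the alkyl groups at both reacting termini make it an electron-rich, hindered diene. The cycloaddition would need heat that a ynol silyl ether, an acetal and a prenyl group tolerate poorly. The pyran still has to be built afterwards.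
- Comparison: the chosen route offers a key precursor reachable in four simple steps and forms the pyran in the same event that sets the substitution pattern.

**Alternative 2:** The pyran is cut so that its C4' methylene is removed, leaving benzofuranone A5. Forward, the diazo reagent A6 adds to the ketone of A5 under boron Lewis acid activation and the ring A carbon migrates, giving chromanone A4.
- For: the oxygen and carbon are attached to ring A before the key step, so no regiochemical question arises at the heterocycle. It is as strong as the chosen route on that point.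
- Against: the key step does not address the real problem, because A5 must already contain the hexasubstituted ring A. The ketone of A5 is flanked by a quaternary carbon and a peri arylethyl group and is deactivated by the ring oxygen. Migration of the quaternary carbon can compete with aryl migration. The free salicylate hydroxyl can be methylated by A6, and the Lewis acid can close the prenyl group onto the neighbouring phenol. A4 then needs reduction and dehydration, again under conditions that threaten the prenyl phenol.
- Comparison: the chosen route delivers the chromene at the correct oxidation level in one step, before any prenyl group is present.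

**Alternative 3:** Ring A is cut at C1–C6 and C2–C3 at the cyclohexanedione level. Forward, the malonate A9 adds in Michael fashion to enone A8, which already carries the future prenyl chain, and a Claisen closure gives the cyclic diketo ester A7 (racemic trans).
- For: it is the shortest route and uses the cheapest materials. All four carbon substituents of ring A are placed by one annulation, the two stereocentres of A7 vanish on aromatization, and in the resulting resorcylate only C5 is free, so condensation with aldehyde 7 could close the pyran only there. On step economy this alternative is stronger than the chosen route.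
- Against: A7 must be dehydrogenated to the arene with the trisubstituted prenyl alkene present. Halogen- or quinone-based aromatizations attack that alkene or cyclize it onto the adjacent enol or phenol oxygen, which would form the wrong heterocycle at C3. The subsequent chromene condensation must take place on an ester-deactivated ring beside the arylethyl chain.
- Comparison: the chosen route never oxidizes anything in the presence of the prenyl group and closes the pyran before the prenyl group exists. It pays for this with more steps.

Key step: step 5

## Steps

**Step 1**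
Reactants: 1 hydroquinone
Product: 2 4-(methoxymethoxy)phenol
Conditions: 1 (3 equiv), NaH (1 equiv), MOMCl (1 equiv), DMF, 0 °C to rt, under N2
Reagents that add atoms: chloromethyl methyl ether, COCCl
Why: Williamson-type O-alkylation of the mono-phenoxide with the chloromethyl ether; the threefold excess of 1 keeps double protection low and unreacted 1 is washed out with water.

**Step 2**
Reactants: 2 4-(methoxymethoxy)phenol
Product: 3 2,6-dibromo-4-(methoxymethoxy)phenol
Conditions: NBS (2.05 equiv), i-Pr2NH (0.1 equiv), CH2Cl2, 0 °C to rt, dark
Reagents that add atoms: N-bromosuccinimide, O=C1CCC(=O)N1Br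
Why: Amine-catalysed electrophilic aromatic bromination: the free hydroxyl is the stronger activator and the N-bromoamine delivers bromine to both positions ortho to it (para is blocked), while the neutral medium spares the acetal.

**Step 3**
Reactants: 3 2,6-dibromo-4-(methoxymethoxy)phenol
Product: 4 [2,6-dibromo-4-(methoxymethoxy)phenoxy]trimethylsilane
Conditions: HMDS (1 equiv), THF, 70 °C; evaporate
Reagents that add atoms: hexamethyldisilazane, C[Si](C)(C)N[Si](C)(C)C
Why: O-Silylation of the acidic, hindered phenol with the silazane; ammonia is the only by-product, so 4 is obtained by evaporation and used without aqueous contact.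

**Step 4**
Reactants: 4 [2,6-dibromo-4-(methoxymethoxy)phenoxy]trimethylsilane
Product: 6 2-bromo-4-(methoxymethoxy)-6-(trimethylsilyl)phenyl trifluoromethanesulfonate, via lithium phenolate 5 (not isolated)
Conditions: n-BuLi (1.05 equiv), THF, −100 to −78 °C; then Tf2O (1.2 equiv), −78 °C
Reagents that add atoms: n-butyllithium, [Li]CCCC (lithium in 5 only); trifluoromethanesulfonic anhydride, O=S(=O)(OS(=O)(=O)C(F)(F)F)C(F)(F)F
Why: Bromine-lithium exchange at one of the two equivalent bromines is followed by a fast anionic 1,3 O-to-C silyl shift (retro-Brook rearrangement), and phenolate 5 is then O-triflated. Once the phenolate has formed, the second bromine is deactivated toward exchange; the sequence is the standard entry to ortho-silyl aryl triflates.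

**Step 5**
Reactants: 6 2-bromo-4-(methoxymethoxy)-6-(trimethylsilyl)phenyl trifluoromethanesulfonate; 7 3-methylbut-2-enal
Product: 11 5-bromo-7-(methoxymethoxy)-2,2-dimethyl-2H-chromene, via aryne 8 (not isolated), via benzoxete 9 (not isolated), via ortho-quinone methide 10 (not isolated)
Conditions: CsF (3 equiv), 7 (5 equiv), MeCN, rt, slow addition of 6
Reagents that add atoms: none
Why: Fluoride attacks silicon of 6 and the aryl anion expels triflate to give aryne 8; the carbonyl oxygen of 7 adds to the aryne carbon remote from bromine, and the aryl anion, now beside bromine, collapses onto the oxocarbenium carbon faster than it can lose bromide, a formal (2+2) cycloaddition that gives benzoxete 9. Thermal 4π electrocyclic opening of the strained four-membered ring gives ortho-quinone methide 10, and a thermal disrotatory oxa-6π electrocyclization forms the O–CMe2 bond, closes the six-membered pyran (the only ring formed) and restores aromaticity in 11; this is the known annulation of arynes with α,β-unsaturated aldehydes to 2H-chromenes. No stereocentre is created. The step needs oxygen to end up meta and carbon ortho to bromine: the inductively withdrawing bromine beside the triple bond stabilizes negative charge on its neighbouring carbon and shields that carbon, so the nucleophilic oxygen goes to the distal one, whereas the more distant acetal oxygen has only a small, opposing influence. The bromine also pushes the dimethylvinyl group of 10 to the carbonyl side, which is the geometry that can cyclize. Excess 7 and slow addition of 6 keep the aryne concentration low, so that 10 cyclizes before it meets a second aryne. The s-trans preference of the enal and its hindered CMe2 terminus disfavour a direct (4+2) addition that would give the 4H-chromene skeleton.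

**Step 6**
Reactants: 12 4-acetoxystyrene
Product: 13 4-vinylphenol
Conditions: K2CO3 (0.2 equiv), MeOH, 0 °C to rt; AcOH quench, concentrate cold
Reagents that add atoms: none
Why: Carbonate-catalysed transesterification of the aryl acetate with methanol; 13 polymerizes readily, so it is neutralized, concentrated cold and silylated at once.

**Step 7**
Reactants: 13 4-vinylphenol
Product: 14 triisopropyl(4-vinylphenoxy)silane
Conditions: TIPSCl (1.1 equiv), imidazole (2.2 equiv), DMF, 0 °C to rt
Reagents that add atoms: chlorotriisopropylsilane, CC(C)[Si](Cl)(C(C)C)C(C)C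
Why: Imidazole-promoted O-silylation; the triisopropylsilyl ether is chosen because it survives aqueous base and alkyllithiums and, unlike an acetal, does not direct metalation on the remote ring.

**Step 8**
Reactants: 14 triisopropyl(4-vinylphenoxy)silane; 11 5-bromo-7-(methoxymethoxy)-2,2-dimethyl-2H-chromene
Product: 16 triisopropyl(4-{2-[7-(methoxymethoxy)-2,2-dimethyl-2H-chromen-5-yl]ethyl}phenoxy)silane, via alkylborane 15 (not isolated)
Conditions: 14 (1.3 equiv), 9-BBN (1.3 equiv), THF, 0 °C to rt; then 11, PdCl2(dppf)·CH2Cl2 (5 mol %), K3PO4 (3 M aq, 3 equiv), DMF, 60 °C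
Reagents that add atoms: 9-borabicyclo[3.3.1]nonane, B1C2CCCC1CCC2 (its atoms are carried by 15 only)
Why: Anti-Markovnikov hydroboration of the styrene with the bulky dialkylborane puts boron on the terminal carbon, and B-alkyl Suzuki-Miyaura coupling (oxidative addition of zerovalent palladium into the C–Br bond, base-assisted transmetalation, reductive elimination favoured over β-hydride elimination by the wide bite angle of dppf) forms the aryl–CH2 bond. No B–H remains when 11 is added, so the chromene alkene is not hydroborated.

**Step 9**
Reactants: 16 triisopropyl(4-{2-[7-(methoxymethoxy)-2,2-dimethyl-2H-chromen-5-yl]ethyl}phenoxy)silane; 17 1-bromo-3-methylbut-2-ene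
Product: 20 triisopropyl(4-{2-[7-(methoxymethoxy)-2,2-dimethyl-8-(3-methylbut-2-en-1-yl)-2H-chromen-5-yl]ethyl}phenoxy)silane, via 8-lithiochromene 18 (not isolated), via 8-cupriochromene 19 (not isolated)
Conditions: n-BuLi (1.2 equiv), THF, 0 °C; CuBr·SMe2 (1.2 equiv), −40 °C; 17 (1.5 equiv), −40 to 0 °C
Reagents that add atoms: n-butyllithium, [Li]CCCC (lithium in 18 only); CuBr·SMe2, Br[Cu].CSC (copper in 19 only)
Why: Directed ortho-metalation: the C8 hydrogen lies between the acetal oxygen and the ring oxygen and is the most acidic and best coordinated site, so n-BuLi should give 18 selectively. Transmetalation to arylcopper 19 makes the allylic substitution occur at the primary carbon of 17 (SN2 mode) and suppresses the 1,1-dimethylallyl isomer.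

**Step 10**
Reactants: 20 triisopropyl(4-{2-[7-(methoxymethoxy)-2,2-dimethyl-8-(3-methylbut-2-en-1-yl)-2H-chromen-5-yl]ethyl}phenoxy)silane
Product: 22 methyl 7-(methoxymethoxy)-2,2-dimethyl-8-(3-methylbut-2-en-1-yl)-5-{2-[4-(triisopropylsilyloxy)phenyl]ethyl}-2H-chromene-6-carboxylate, via 6-lithiochromene 21 (not isolated)
Conditions: s-BuLi (1.3 equiv), TMEDA (1.3 equiv), THF, −78 °C; cannulate into ClCO2Me (3 equiv), THF, −78 °C to rt
Reagents that add atoms: sec-butyllithium, [Li]C(C)CC (lithium in 21 only); methyl chloroformate, COC(=O)Cl
Why: With C8 blocked, C6 is the only position left ortho to the acetal, and s-BuLi/TMEDA at low temperature should remove that ring hydrogen kinetically through pre-coordination to the acetal (directed ortho-metalation). Inverse addition of 21 to excess chloroformate gives the ester, whose two ortho substituents protect it from a second addition.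

**Step 11**
Reactants: 22 methyl 7-(methoxymethoxy)-2,2-dimethyl-8-(3-methylbut-2-en-1-yl)-5-{2-[4-(triisopropylsilyloxy)phenyl]ethyl}-2H-chromene-6-carboxylate
Product: 23 methyl 7-hydroxy-2,2-dimethyl-8-(3-methylbut-2-en-1-yl)-5-{2-[4-(triisopropylsilyloxy)phenyl]ethyl}-2H-chromene-6-carboxylate
Conditions: HCl (0.5 M in MeOH, 0.3 equiv), THF, 0 °C to rt
Reagents that add atoms: none
Why: Acid-catalysed acetal exchange with methanol; the acetal sits between an ester and a prenyl group, is twisted out of conjugation and is assisted by the ester carbonyl, so it should cleave under mild conditions, and the freed phenol is held in a hydrogen bond to the ester, which lowers its tendency to add to the prenyl alkene. The aryl triisopropylsilyl ether tolerates dilute methanolic acid, and its partial loss would only give 24 early.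

**Step 12**
Reactants: 23 methyl 7-hydroxy-2,2-dimethyl-8-(3-methylbut-2-en-1-yl)-5-{2-[4-(triisopropylsilyloxy)phenyl]ethyl}-2H-chromene-6-carboxylate
Product: 24 methyl 7-hydroxy-5-[2-(4-hydroxyphenyl)ethyl]-2,2-dimethyl-8-(3-methylbut-2-en-1-yl)-2H-chromene-6-carboxylate
Conditions: TBAF (1.1 equiv), AcOH (1.1 equiv), THF, 0 °C to rt
Reagents that add atoms: none
Why: Fluoride-induced cleavage of the aryl silyl ether, driven by Si–F bond formation; acetic acid buffers the phenoxide so that the ester and the chromene are untouched.

## Compound list

1 | hydroquinone (benzene-1,4-diol) | Oc1ccc(O)cc1 | starting material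
2 | 4-(methoxymethoxy)phenol | COCOc1ccc(O)cc1 | intermediate
3 | 2,6-dibromo-4-(methoxymethoxy)phenol | COCOc1cc(Br)c(O)c(Br)c1 | intermediate
4 | [2,6-dibromo-4-(methoxymethoxy)phenoxy]trimethylsilane | COCOc1cc(Br)c(O[Si](C)(C)C)c(Br)c1 | intermediate
5 | lithium 2-bromo-4-(methoxymethoxy)-6-(trimethylsilyl)phenolate (formed in the flask) | COCOc1cc(Br)c([O-])c([Si](C)(C)C)c1.[Li+] | intermediate
6 | 2-bromo-4-(methoxymethoxy)-6-(trimethylsilyl)phenyl trifluoromethanesulfonate | COCOc1cc(Br)c(OS(=O)(=O)C(F)(F)F)c([Si](C)(C)C)c1 | intermediate
7 | 3-methylbut-2-enal | CC(C)=CC=O | starting material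
8 | 3-bromo-5-(methoxymethoxy)benzyne (3-bromo-5-(methoxymethoxy)-1,2-didehydrobenzene; formed in the flask) | COCOC1=CC#CC(Br)=C1 | intermediate
9 | 3-bromo-5-(methoxymethoxy)-2-(2-methylprop-1-en-1-yl)-2H-benzo[b]oxete (racemic; formed in the flask) | COCOc1cc(Br)c2C(C=C(C)C)Oc2c1 | intermediate
10 | (6E)-5-bromo-3-(methoxymethoxy)-6-(3-methylbut-2-en-1-ylidene)cyclohexa-2,4-dien-1-one (dimethylvinyl group on the carbonyl side; formed in the flask) | COCOC1=CC(=O)/C(=C\C=C(C)C)C(Br)=C1 | intermediate
11 | 5-bromo-7-(methoxymethoxy)-2,2-dimethyl-2H-chromene | COCOc1cc(Br)c2C=CC(C)(C)Oc2c1 | intermediate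
12 | 4-acetoxystyrene (4-ethenylphenyl acetate) | CC(=O)Oc1ccc(C=C)cc1 | starting material
13 | 4-vinylphenol | C=Cc1ccc(O)cc1 | intermediate
14 | triisopropyl(4-vinylphenoxy)silane | C=Cc1ccc(O[Si](C(C)C)(C(C)C)C(C)C)cc1 | intermediate
15 | 9-{2-[4-(triisopropylsilyloxy)phenyl]ethyl}-9-borabicyclo[3.3.1]nonane (formed in the flask) | CC(C)[Si](Oc1ccc(CCB2C3CCCC2CCC3)cc1)(C(C)C)C(C)C | intermediate
16 | triisopropyl(4-{2-[7-(methoxymethoxy)-2,2-dimethyl-2H-chromen-5-yl]ethyl}phenoxy)silane | COCOc1cc(CCc2ccc(O[Si](C(C)C)(C(C)C)C(C)C)cc2)c2C=CC(C)(C)Oc2c1 | intermediate
17 | 1-bromo-3-methylbut-2-ene | CC(C)=CCBr | starting material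
18 | (7-(methoxymethoxy)-2,2-dimethyl-5-{2-[4-(triisopropylsilyloxy)phenyl]ethyl}-2H-chromen-8-yl)lithium (formed in the flask) | [Li]c1c(OCOC)cc(CCc2ccc(O[Si](C(C)C)(C(C)C)C(C)C)cc2)c2C=CC(C)(C)Oc12 | intermediate
19 | (7-(methoxymethoxy)-2,2-dimethyl-5-{2-[4-(triisopropylsilyloxy)phenyl]ethyl}-2H-chromen-8-yl)copper (formed in the flask) | [Cu]c1c(OCOC)cc(CCc2ccc(O[Si](C(C)C)(C(C)C)C(C)C)cc2)c2C=CC(C)(C)Oc12 | intermediate
20 | triisopropyl(4-{2-[7-(methoxymethoxy)-2,2-dimethyl-8-(3-methylbut-2-en-1-yl)-2H-chromen-5-yl]ethyl}phenoxy)silane | COCOc1cc(CCc2ccc(O[Si](C(C)C)(C(C)C)C(C)C)cc2)c2C=CC(C)(C)Oc2c1CC=C(C)C | intermediate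
21 | (7-(methoxymethoxy)-2,2-dimethyl-8-(3-methylbut-2-en-1-yl)-5-{2-[4-(triisopropylsilyloxy)phenyl]ethyl}-2H-chromen-6-yl)lithium (formed in the flask) | [Li]c1c(OCOC)c(CC=C(C)C)c2OC(C)(C)C=Cc2c1CCc1ccc(O[Si](C(C)C)(C(C)C)C(C)C)cc1 | intermediate
22 | methyl 7-(methoxymethoxy)-2,2-dimethyl-8-(3-methylbut-2-en-1-yl)-5-{2-[4-(triisopropylsilyloxy)phenyl]ethyl}-2H-chromene-6-carboxylate | COC(=O)c1c(OCOC)c(CC=C(C)C)c2OC(C)(C)C=Cc2c1CCc1ccc(O[Si](C(C)C)(C(C)C)C(C)C)cc1 | intermediate
23 | methyl 7-hydroxy-2,2-dimethyl-8-(3-methylbut-2-en-1-yl)-5-{2-[4-(triisopropylsilyloxy)phenyl]ethyl}-2H-chromene-6-carboxylate | COC(=O)c1c(O)c(CC=C(C)C)c2OC(C)(C)C=Cc2c1CCc1ccc(O[Si](C(C)C)(C(C)C)C(C)C)cc1 | intermediate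
24 | methyl 7-hydroxy-5-[2-(4-hydroxyphenyl)ethyl]-2,2-dimethyl-8-(3-methylbut-2-en-1-yl)-2H-chromene-6-carboxylate | COC(=O)c1c(O)c(CC=C(C)C)c2c(c1CCc1ccc(O)cc1)C=CC(C)(C)O2 | target

## Step count and least certain steps

Total step count: 12. Longest linear sequence: 10 steps (steps 1, 2, 3, 4, 5, 8, 9, 10, 11, 12); the side branch is steps 6 and 7.

**Step 5 (key step).** Three processes could divert the aryne or the quinone methide:
- The aryne may be consumed by an ene reaction with the allylic methyl groups of 7, or by the dienolate formed when fluoride removes a γ-hydrogen of 7.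
- Quinone methide 10 may be captured by a second aryne before it cyclizes.
- The acetal oxygen may erode the bromine-controlled regioselectivity.

Fallback: this sets out from 6 and removes the enal from the aryne event while keeping the bromine control. The aryne is generated with CsF in N,N-dimethylformamide as solvent. Insertion into the formamide carbonyl and aqueous hydrolysis should give 2-bromo-6-hydroxy-4-(methoxymethoxy)benzaldehyde F1. Addition of Me2C=CHMgBr (2.2 equiv, THF, 0 °C) would give the racemic allylic benzylic alcohol 3-bromo-2-(1-hydroxy-3-methylbut-2-en-1-yl)-5-(methoxymethoxy)phenol F2. Heating F2 in toluene over MgSO4 dehydrates it to the same ortho-quinone methide 10, which electrocyclizes, and the route is rejoined at 11.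

**Step 10.** The C6 hydrogen is flanked by the acetal and the arylethyl chain, so ring metalation may be slow. It may be overtaken by deprotonation of the benzylic and allylic CH2 of the prenyl group or by addition of the alkyllithium to the chromene alkene. A second addition of 21 to the product ester is a smaller risk.

Fallback: this sets out from 20 and replaces the metalation by a phenol-directed carboxylation.
- Mild methanolic acid removes the acetal to give 2,2-dimethyl-8-(3-methylbut-2-en-1-yl)-5-{2-[4-(triisopropylsilyloxy)phenyl]ethyl}-2H-chromen-7-ol F3.
- Heating F3 with methyl magnesium carbonate, MeOMgOCO2Me, in DMF at 120 °C carboxylates the only free position ortho to the phenol through the magnesium chelate. Acidic work-up gives 7-hydroxy-2,2-dimethyl-8-(3-methylbut-2-en-1-yl)-5-{2-[4-(triisopropylsilyloxy)phenyl]ethyl}-2H-chromene-6-carboxylic acid F4.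
- Esterification of F4 with (trimethylsilyl)diazomethane in toluene/MeOH at 0 °C rejoins the route at 23.
- If the silyl ether is lost in the hot basic medium, the same esterification gives 24 directly.

**Step 9.** Metalation may be incomplete. The allylic bromide may also be attacked at its tertiary end or homocoupled, which would give isomeric or dimeric material that is hard to separate.

Fallback: this sets out from 16 and separates the C–C bond formation from the prenyl regiochemistry. Lithio species 18 is trapped with allyl bromide, for which both modes of attack give the same product, triisopropyl(4-{2-[7-(methoxymethoxy)-2,2-dimethyl-8-(prop-2-en-1-yl)-2H-chromen-5-yl]ethyl}phenoxy)silane F5. Cross-metathesis of F5 with excess 2-methylbut-2-ene and the second-generation Grubbs catalyst RuCl2(H2IMes)(PCy3)(=CHPh) in CH2Cl2 at 40 °C converts the allyl into the prenyl group and rejoins the route at 20. The hindered cis alkene of the chromene, next to a quaternary carbon, is expected to stay out of the metathesis.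

**Step 11.** Under acid the liberated phenol may add across the neighbouring prenyl double bond to close a chroman, or the chromene may be hydrated.

Fallback: this sets out from 16, before the prenyl group is present, and exchanges the acetal for a fluoride-labile one.
- Methanolic HCl gives 2,2-dimethyl-5-{2-[4-(triisopropylsilyloxy)phenyl]ethyl}-2H-chromen-7-ol F6.
- NaH and 2-(trimethylsilyl)ethoxymethyl chloride in THF give triisopropyl[4-(2-{2,2-dimethyl-7-[2-(trimethylsilyl)ethoxymethoxy]-2H-chromen-5-yl}ethyl)phenoxy]silane F7.
- The metalation and prenylation of step 9, with this acetal as director, give triisopropyl[4-(2-{2,2-dimethyl-8-(3-methylbut-2-en-1-yl)-7-[2-(trimethylsilyl)ethoxymethoxy]-2H-chromen-5-yl}ethyl)phenoxy]silane F8.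
- The metalation and methoxycarbonylation of step 10 give methyl 2,2-dimethyl-8-(3-methylbut-2-en-1-yl)-5-{2-[4-(triisopropylsilyloxy)phenyl]ethyl}-7-[2-(trimethylsilyl)ethoxymethoxy]-2H-chromene-6-carboxylate F9.
- Excess TBAF in THF/DMPU at 60 °C, with an acetic acid quench, removes both silicon-based groups from F9 and arrives at 24 without any acid exposure of the prenyl phenol.

## Further compounds

F1 | step 5 | 2-bromo-6-hydroxy-4-(methoxymethoxy)benzaldehyde | COCOc1cc(O)c(C=O)c(Br)c1
F2 | step 5 | 3-bromo-2-(1-hydroxy-3-methylbut-2-en-1-yl)-5-(methoxymethoxy)phenol (racemic) | COCOc1cc(O)c(C(O)C=C(C)C)c(Br)c1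
F3 | step 10 | 2,2-dimethyl-8-(3-methylbut-2-en-1-yl)-5-{2-[4-(triisopropylsilyloxy)phenyl]ethyl}-2H-chromen-7-ol | Oc1cc(CCc2ccc(O[Si](C(C)C)(C(C)C)C(C)C)cc2)c2C=CC(C)(C)Oc2c1CC=C(C)C
F4 | step 10 | 7-hydroxy-2,2-dimethyl-8-(3-methylbut-2-en-1-yl)-5-{2-[4-(triisopropylsilyloxy)phenyl]ethyl}-2H-chromene-6-carboxylic acid | OC(=O)c1c(O)c(CC=C(C)C)c2OC(C)(C)C=Cc2c1CCc1ccc(O[Si](C(C)C)(C(C)C)C(C)C)cc1
F5 | step 9 | triisopropyl(4-{2-[7-(methoxymethoxy)-2,2-dimethyl-8-(prop-2-en-1-yl)-2H-chromen-5-yl]ethyl}phenoxy)silane | COCOc1cc(CCc2ccc(O[Si](C(C)C)(C(C)C)C(C)C)cc2)c2C=CC(C)(C)Oc2c1CC=C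
F6 | step 11 | 2,2-dimethyl-5-{2-[4-(triisopropylsilyloxy)phenyl]ethyl}-2H-chromen-7-ol | Oc1cc(CCc2ccc(O[Si](C(C)C)(C(C)C)C(C)C)cc2)c2C=CC(C)(C)Oc2c1
F7 | step 11 | triisopropyl[4-(2-{2,2-dimethyl-7-[2-(trimethylsilyl)ethoxymethoxy]-2H-chromen-5-yl}ethyl)phenoxy]silane | C[Si](C)(C)CCOCOc1cc(CCc2ccc(O[Si](C(C)C)(C(C)C)C(C)C)cc2)c2C=CC(C)(C)Oc2c1
F8 | step 11 | triisopropyl[4-(2-{2,2-dimethyl-8-(3-methylbut-2-en-1-yl)-7-[2-(trimethylsilyl)ethoxymethoxy]-2H-chromen-5-yl}ethyl)phenoxy]silane | C[Si](C)(C)CCOCOc1cc(CCc2ccc(O[Si](C(C)C)(C(C)C)C(C)C)cc2)c2C=CC(C)(C)Oc2c1CC=C(C)C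
F9 | step 11 | methyl 2,2-dimethyl-8-(3-methylbut-2-en-1-yl)-5-{2-[4-(triisopropylsilyloxy)phenyl]ethyl}-7-[2-(trimethylsilyl)ethoxymethoxy]-2H-chromene-6-carboxylate | COC(=O)c1c(OCOCC[Si](C)(C)C)c(CC=C(C)C)c2OC(C)(C)C=Cc2c1CCc1ccc(O[Si](C(C)C)(C(C)C)C(C)C)cc1
A1 | alternative 1 | methyl 2-(methoxymethoxy)-6-{2-[4-(methoxymethoxy)phenyl]ethyl}-3-(3-methylbut-2-enyl)-4-(triisopropylsilyloxy)benzoate | COC(=O)c1c(OCOC)c(CC=C(C)C)c(O[Si](C(C)C)(C(C)C)C(C)C)cc1CCc1ccc(OCOC)cc1
A2 | alternative 1 | methyl 4-(methoxymethoxy)-6-{2-[4-(methoxymethoxy)phenyl]ethyl}-3-(3-methylbut-2-enyl)-2-oxo-2H-pyran-5-carboxylate | COC(=O)C1=C(CCc2ccc(OCOC)cc2)OC(=O)C(CC=C(C)C)=C1OCOC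
A3 | alternative 1 | (triisopropylsilyloxy)acetylene | C#CO[Si](C(C)C)(C(C)C)C(C)C
A4 | alternative 2 | methyl 5-{2-[4-(tert-butyldimethylsilyloxy)phenyl]ethyl}-7-hydroxy-2,2-dimethyl-8-(3-methylbut-2-enyl)-3-oxochromane-6-carboxylate | COC(=O)c1c(O)c(CC=C(C)C)c2OC(C)(C)C(=O)Cc2c1CCc1ccc(O[Si](C)(C)C(C)(C)C)cc1
A5 | alternative 2 | methyl 4-{2-[4-(tert-butyldimethylsilyloxy)phenyl]ethyl}-6-hydroxy-2,2-dimethyl-7-(3-methylbut-2-enyl)-3-oxo-2,3-dihydro-1-benzofuran-5-carboxylate | COC(=O)c1c(O)c(CC=C(C)C)c2OC(C)(C)C(=O)c2c1CCc1ccc(O[Si](C)(C)C(C)(C)C)cc1
A6 | alternative 2 | (trimethylsilyl)diazomethane | C[Si](C)(C)C=[N+]=[N-]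
A7 | alternative 3 | methyl trans-2-hydroxy-6-{2-[4-(methoxymethoxy)phenyl]ethyl}-3-(3-methylbut-2-enyl)-4-oxocyclohex-2-ene-1-carboxylate (racemic, one enantiomer drawn) | COC(=O)[C@H]1[C@H](CCc2ccc(OCOC)cc2)CC(=O)C(CC=C(C)C)=C1O
A8 | alternative 3 | (E)-1-[4-(methoxymethoxy)phenyl]-9-methyldeca-3,8-dien-5-one | COCOc1ccc(CC/C=C/C(=O)CCC=C(C)C)cc1
A9 | alternative 3 | dimethyl malonate | COC(=O)CC(=O)OC
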